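The data come from a simulation for an exercise; the scatter is artificial.

The pitfall in a fed flask is to read the quiet first minutes as a fixed delay on the clock, because time and free monomer rise together there and a delay by the clock says little about a flask charged at once.

| flask | free monomer | capture agent | initiator | temperature | remark | time |
|---|---|---|---|---|---|---|
| red | 0.20 M (fed, over 15 min) | 0.040 M | 20 mM | 65 °C | run made earlier |  |
| blue | 0.20 M (fed, over 15 min) | 0.090 M | 20 mM | 80 °C | run made earlier |  |
| green | 0.20 M (fed, over 15 min) | 0.060 M | 30 mM | 65 °C | run made earlier |  |
| Saturday's | 0.20 M (fed, over 15 min) | 0.0600 M | 20 mM | 80 °C |  | 15 min |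
| Thursday's | 0.20 M | 0.0600 M | 20 mM | 80 °C | everything together at the start | 15 min |

| run | time / min | monomer in chains / % | free monomer / % |
|---|---|---|---|
| red | 3.00 | 0.6 | 20.3 |
| red | 4.00 | 0 | 26.8 |
| red | 6.00 | 0.4 | 39.1 |
| red | 10.0 | 0.8 | 65.1 |
| red | 20.0 | 12.2 | 86.2 |
| red | 30.0 | 27.7 | 71.8 |
| blue | 2.50 | 0 | 16.3 |
| blue | 5.00 | 0.6 | 32.8 |
| blue | 8.00 | 2.7 | 50.2 |
| blue | 10.0 | 4.8 | 62.3 |
| blue | 12.0 | 7.1 | 71.6 |
| blue | 15.0 | 13.8 | 86.2 |
| green | 3.00 | 0.3 | 19.8 |
| green | 5.00 | 0.2 | 33.5 |
| green | 8.00 | 1.0 | 52.5 |
| green | 15.0 | 8.1 | 92.3 |
| green | 30.0 | 32.3 | 67.8 |

(scatter of a reading: 0.5 percentage points)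

- the numbers in the tables scatter with a standard deviation of 0.5 percentage points
- percentages count the whole charge, also what has not yet gone in
- a reading or a percentage of monomer in chains counts all its forms, free or not

* the flask that ends with the higher amount of monomer in chains, in percent of the free monomer charged, or "neither" when 2 percentage points or less lies between them (Saturday's / Thursday's / neither)
* final monomer in chains, as a percentage of the free monomer charged, in Saturday's
* final monomer in chains, as a percentage of the free monomer charged, in Thursday's

In blue, monomer in chains goes from 2.7% at 8.00 min to 13.8% at 15.0 min, which reads as a power of time of 2.60. On a steady feed, with the loss during the feed set aside, a constant rate per free monomer gives a power of 2 and a rate in the square of free monomer gives 3, and the reading stands nearer 3, though the scatter of the early reading leaves that open. This reckoning therefore commits to the square. Let x be c(free monomer) over its charge, and let chains, as a share of the charge, grow at g times the square of x. Here g is an apparent second-order rate constant.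

With the loss during the feed set aside, x climbs steadily to one, so its square averages a third over the feed, and chains at its end are roughly g times a third of the dosing time. This step is rough: blue's free monomer reads 86.2% at 15.0 min, below the full charge, so the mean of the square lies lower and g read this way comes out low. Blue thus gives 0.0276 /min. Blue matches Saturday's in feed, initiator and temperature, but carries 0.090 M of capture agent against 0.0600 M. The runs give no clean power for capture agent, so the reckoning takes 0.5, halfway between no effect and inverse proportion. That makes the chain coefficient for both new flasks 0.0338 /min.

The time scales then form a ladder. The feed takes 15 min. The chain time, the inverse of g, is 29.6 min, longer than the feed, so Saturday's should end still holding mostly free monomer, at 16.9% in chains. Slower still, green's free monomer at 65 °C falls after its feed with a time read as 48.6 min. In Thursday's, x starts at one and falls as the reciprocal of one plus g times time, which leaves 33.6% in chains, 17 percentage points above Saturday's.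

The forecast says Thursday's, with 21% and 33%, on the ground that “Thursday has all monomer present”. The flasks give 16.4% for Saturday's and 35.8% for Thursday's, so Thursday's ends higher.

    free monomer + initiator → living end + monomer in chains (k = 0.140 /M/min, Ea = 91.0 kJ/mol)
    free monomer + living end → monomer in chains + living end, rate k2*[living end]*[free monomer] (k = 37.0 /M/min, Ea = 45.0 kJ/mol)
    initiator + monomer in chains ⇌ idle complex, settled at all times (K = 1.60 /M, ΔH = −45.0 kJ/mol)
    monomer in chains → over-reaction product (k = 0.0180 /min, Ea = 108 kJ/mol)
    living end + capture agent → trapped intermediate (k = 6.00 /M/min, Ea = 73.0 kJ/mol)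
    (constants at 80 °C)

In the scheme, free monomer enters twice, once making the living end and once adding to it. The chain coefficient stood 0.50 points above Saturday's result and 2.2 points below Thursday's. The neighbour is Saturday's with 0.036 M of capture agent. The same square root gives it a coefficient of 0.0436 /min, and a third of the feed time then gives 21.8% in chains. That flask stands at 21.1%.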